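**Plan**
- Cuts: (i) the bond from benzofuran C2 to the diaryl methine carbon, made last; (ii) the bond from that carbon to ring A; (iii) the furan ring (O1–C2 and C3–C3a); (iv) both aryl–C(=O) bonds, which go back to one Friedel–Crafts acylation of phloroglucinol.
- Forward: phloroglucinol → isovalerylphloroglucinol → bis-benzyl ether 4, from which both halves grow. Half B: O-allylation, Claisen rearrangement, oxidative cleavage/cyclodehydration to the benzofuran, then C2–H borylation to boronic acid 10. Half A: ortho-hydroxyalkylation of 4 with (S)-glyceraldehyde acetonide, then acetonide removal to triol 13.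
- Union: 13 + 10 by a hydroxyl-directed boron-to-carbon transfer onto an o-quinone methide; hydrogenolysis of the four benzyl ethers ends the route.
- Enabling feature: the methine carbon sits on ring A ortho to a phenolic O–H, so it can become the exocyclic carbon of an o-quinone methide. Its neighbour carries the secondary OH that can hold boron. The partner is C2 of the benzofuran, α to the ring oxygen, which migrates readily from boron.
- Stereochemistry: the carbinol carbon comes from the chiral pool ((S)-glyceraldehyde acetonide). The methine centre is set in the key step by 1,2-induction from it; both benzylic epimers of the precursor converge on one configuration.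

Key step: step 9

Remark: 11 is taken as a purchasable reagent (used freshly distilled); the carbinol carbon keeps its geometry throughout, and its descriptor changes between S and R only because the CIP ranking of its neighbours changes.

**Route**

Step 1
Reactants: 1 phloroglucinol; 2 isovaleryl chloride
Product: 3 3-methyl-1-(2,4,6-trihydroxyphenyl)butan-1-one
Conditions: AlCl3 (3 equiv), PhNO2/CH2Cl2, 0 °C to rt; aq HCl
Reagents that add atoms: none
Why: Friedel–Crafts C-acylation of the symmetric triol, which should stop after one acyl group because the hydrogen-bonded ketone deactivates the ring.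

Step 2
Reactants: 3 3-methyl-1-(2,4,6-trihydroxyphenyl)butan-1-one
Product: 4 1-[2,4-bis(benzyloxy)-6-hydroxyphenyl]-3-methylbutan-1-one
Conditions: BnBr (2.1 equiv), K2CO3 (2.2 equiv), DMF, rt
Reagents that add atoms: benzyl bromide, BrCc1ccccc1
Why: Williamson etherification takes the para hydroxyl and one ortho hydroxyl, while the last ortho hydroxyl, locked in a hydrogen bond to the ketone, should remain free.

Step 3
Reactants: 4 1-[2,4-bis(benzyloxy)-6-hydroxyphenyl]-3-methylbutan-1-one
Product: 5 1-[2-(allyloxy)-4,6-bis(benzyloxy)phenyl]-3-methylbutan-1-one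
Conditions: allyl bromide (1.5 equiv), K2CO3, DMF, 60 °C
Reagents that add atoms: allyl bromide, C=CCBr
Why: Williamson O-allylation of the chelated phenol under more forcing conditions places the future C2/C3 unit of the furan on the oxygen that becomes O1.

Step 4
Reactants: 5 1-[2-(allyloxy)-4,6-bis(benzyloxy)phenyl]-3-methylbutan-1-one
Product: 6 1-[3-allyl-4,6-bis(benzyloxy)-2-hydroxyphenyl]-3-methylbutan-1-one
Conditions: PhNEt2, 190 °C (sealed tube)
Reagents that add atoms: none
Why: aromatic Claisen rearrangement ([3,3]) moves the allyl group to the only free ortho carbon, the other ortho position being blocked by the acyl group.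

Step 5
Reactants: 6 1-[3-allyl-4,6-bis(benzyloxy)-2-hydroxyphenyl]-3-methylbutan-1-one
Product: 8 1-[4,6-bis(benzyloxy)-1-benzofuran-7-yl]-3-methylbutan-1-one, via cyclic hemiacetal 7 (not isolated)
Conditions: OsO4 (cat.), NaIO4, 2,6-lutidine, dioxane/H2O, rt; then TsOH·H2O (cat.), toluene, 80 °C
Reagents that add atoms: none
Why: Lemieux–Johnson cleavage gives the arylacetaldehyde, which closes on the neighbouring phenol to the five-membered hemiacetal, and acid-catalysed dehydration aromatises it to the benzofuran with the acyl group fixed at C7.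

Step 6
Reactants: 8 1-[4,6-bis(benzyloxy)-1-benzofuran-7-yl]-3-methylbutan-1-one
Product: 10 [4,6-bis(benzyloxy)-7-(3-methylbutanoyl)-1-benzofuran-2-yl]boronic acid, via pinacol boronate 9 (not isolated)
Conditions: [Ir(OMe)(cod)]2 (1.5 mol %), dtbpy (3 mol %), B2pin2 (1.0 equiv), THF, rt; then NaIO4, NH4OAc, acetone/H2O, rt
Reagents that add atoms: bis(pinacolato)diboron, CC1(C)OB(OC1(C)C)B1OC(C)(C)C(C)(C)O1; water, O
Why: iridium-catalysed C–H borylation should take the C2–H α to the furan oxygen (C3–H is peri-hindered, C5–H is flanked by two benzyloxy groups, the benzyl C–H bonds react more slowly and the ketone is tolerated), and periodate cleavage of the pinacol unit frees the boronic acid.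

Step 7
Reactants: 4 1-[2,4-bis(benzyloxy)-6-hydroxyphenyl]-3-methylbutan-1-one; 11 (S)-2,2-dimethyl-1,3-dioxolane-4-carbaldehyde
Product: 12 1-[4,6-bis(benzyloxy)-3-{[(4S)-2,2-dimethyl-1,3-dioxolan-4-yl](hydroxy)methyl}-2-hydroxyphenyl]-3-methylbutan-1-one (both benzylic epimers)
Conditions: EtMgBr (1.0 equiv), Et2O, 0 °C; solvent changed to CH2Cl2; 11 (1.2 equiv), rt; aq NH4Cl
Reagents that add atoms: none
Why: ortho-specific hydroxyalkylation (aldol-type Friedel–Crafts reaction) of the magnesium phenolate, which holds the aldehyde at the metal and delivers it to the free ortho carbon; the dioxolane centre comes unchanged from 11 and the new benzylic carbinol is left as a mixture of epimers on purpose.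

Step 8
Reactants: 12 1-[4,6-bis(benzyloxy)-3-{[(4S)-2,2-dimethyl-1,3-dioxolan-4-yl](hydroxy)methyl}-2-hydroxyphenyl]-3-methylbutan-1-one (both benzylic epimers)
Product: 13 1-{4,6-bis(benzyloxy)-2-hydroxy-3-[(2S)-1,2,3-trihydroxypropyl]phenyl}-3-methylbutan-1-one (both epimers at C1 of the chain)
Conditions: AcOH/H2O/THF (4:1:1), rt
Reagents that add atoms: none
Why: mild acetal hydrolysis frees the secondary hydroxyl needed as boron carrier; reversible ionisation at the benzylic carbon in the aqueous medium only interconverts epimers that converge in step 9.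

Step 9
Reactants: 13 1-{4,6-bis(benzyloxy)-2-hydroxy-3-[(2S)-1,2,3-trihydroxypropyl]phenyl}-3-methylbutan-1-one (both epimers at C1 of the chain); 10 [4,6-bis(benzyloxy)-7-(3-methylbutanoyl)-1-benzofuran-2-yl]boronic acid
Product: 15 1-[4,6-bis(benzyloxy)-3-{(1S,2R)-1-[4,6-bis(benzyloxy)-7-(3-methylbutanoyl)-1-benzofuran-2-yl]-2,3-dihydroxypropyl}-2-hydroxyphenyl]-3-methylbutan-1-one, via boron-bound o-quinone methide 14 (not isolated)
Conditions: 10 (1.3 equiv), HFIP/CH2Cl2 (1:4), 4 Å MS, 0 °C to rt; aqueous work-up
Reagents that add atoms: none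
Why: Proposed new method: the 1,2-diol of 13 condenses with 10 to a five-membered dioxaborolane (the only ring formed, a temporary one; no ring of the product is closed), the benzylic C–OH on ring A, which lies ortho to the free phenolic O–H and ortho/para to two benzyloxy groups, ionises in HFIP to the o-quinone methide 14 in which both epimers of 13 have become the same planar species, the quinone-methide oxygen (or solvent) makes boron tetracoordinate, and the benzofuran-2-yl group shifts from boron to the methide carbon through a five-membered B–O–C–C transition state with rearomatisation of ring A, the borate being hydrolysed on work-up. The closest known reaction types are the Petasis borono-Mannich reaction of α-hydroxy aldehydes, where a hydroxyl-bound boronate delivers its group to the neighbouring iminium carbon with anti selectivity, and the diol-catalysed 1,4-addition of aryl and alkenyl boronates to o-quinone methides; the new element is the substrate hydroxyl acting as internal carrier on an o-quinone methide. The new stereocentre is controlled by the adjacent oxygen-bearing carbon from 11: allylic 1,3-strain places its C–H bond in the plane of the quinone methide, the boron-bearing oxygen then lies over one face, and the heteroaryl group should be delivered to that face, which leads to the (1S,2R) arrangement of 15 (the Petasis anti relationship). The step needs ipso transfer from C2 of the benzofuran and not Friedel–Crafts attack through C5, which the C–B bond secures, and it needs transfer to be faster than tautomerisation of 14 to an enol, which the intramolecular delivery and the donor-stabilised, acylphloroglucinol-type quinone methide should favour.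

Step 10
Reactants: 15 1-[4,6-bis(benzyloxy)-3-{(1S,2R)-1-[4,6-bis(benzyloxy)-7-(3-methylbutanoyl)-1-benzofuran-2-yl]-2,3-dihydroxypropyl}-2-hydroxyphenyl]-3-methylbutan-1-one
Product: 16 1-[3-{(1S,2R)-1-[4,6-dihydroxy-7-(3-methylbutanoyl)-1-benzofuran-2-yl]-2,3-dihydroxypropyl}-2,4,6-trihydroxyphenyl]-3-methylbutan-1-one
Conditions: H2 (1 atm), 10% Pd/C, EtOAc/MeOH, rt
Reagents that add atoms: none
Why: hydrogenolysis of the four aryl benzyl ethers under neutral conditions should leave the benzofuran, the hindered hydrogen-bonded aryl ketones and both stereocentres untouched (no C–O bond at either centre is benzylic).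

**Compound list**

1 | phloroglucinol (benzene-1,3,5-triol) | Oc1cc(O)cc(O)c1 | starting material
2 | isovaleryl chloride (3-methylbutanoyl chloride) | CC(C)CC(=O)Cl | starting material
3 | 3-methyl-1-(2,4,6-trihydroxyphenyl)butan-1-one | CC(C)CC(=O)c1c(O)cc(O)cc1O | intermediate
4 | 1-[2,4-bis(benzyloxy)-6-hydroxyphenyl]-3-methylbutan-1-one | CC(C)CC(=O)c1c(OCc2ccccc2)cc(OCc2ccccc2)cc1O | intermediate
5 | 1-[2-(allyloxy)-4,6-bis(benzyloxy)phenyl]-3-methylbutan-1-one | CC(C)CC(=O)c1c(OCc2ccccc2)cc(OCc2ccccc2)cc1OCC=C | intermediate
6 | 1-[3-allyl-4,6-bis(benzyloxy)-2-hydroxyphenyl]-3-methylbutan-1-one | CC(C)CC(=O)c1c(OCc2ccccc2)cc(OCc2ccccc2)c(CC=C)c1O | intermediate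
7 | 1-[4,6-bis(benzyloxy)-2-hydroxy-2,3-dihydro-1-benzofuran-7-yl]-3-methylbutan-1-one (cyclic hemiacetal, not isolated) | CC(C)CC(=O)c1c(OCc2ccccc2)cc(OCc2ccccc2)c2CC(O)Oc12 | intermediate
8 | 1-[4,6-bis(benzyloxy)-1-benzofuran-7-yl]-3-methylbutan-1-one | CC(C)CC(=O)c1c(OCc2ccccc2)cc(OCc2ccccc2)c2ccoc12 | intermediate
9 | 1-[4,6-bis(benzyloxy)-2-(4,4,5,5-tetramethyl-1,3,2-dioxaborolan-2-yl)-1-benzofuran-7-yl]-3-methylbutan-1-one (not isolated) | CC(C)CC(=O)c1c(OCc2ccccc2)cc(OCc2ccccc2)c2cc(B3OC(C)(C)C(C)(C)O3)oc12 | intermediate
10 | [4,6-bis(benzyloxy)-7-(3-methylbutanoyl)-1-benzofuran-2-yl]boronic acid | CC(C)CC(=O)c1c(OCc2ccccc2)cc(OCc2ccccc2)c2cc(B(O)O)oc12 | intermediate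
11 | (S)-2,2-dimethyl-1,3-dioxolane-4-carbaldehyde ((S)-glyceraldehyde acetonide) | O=C[C@@H]1COC(C)(C)O1 | starting material
12 | 1-[4,6-bis(benzyloxy)-3-{[(4S)-2,2-dimethyl-1,3-dioxolan-4-yl](hydroxy)methyl}-2-hydroxyphenyl]-3-methylbutan-1-one, both epimers at the benzylic carbinol | CC(C)CC(=O)c1c(OCc2ccccc2)cc(OCc2ccccc2)c(C(O)[C@@H]2COC(C)(C)O2)c1O | intermediate
13 | 1-{4,6-bis(benzyloxy)-2-hydroxy-3-[(2S)-1,2,3-trihydroxypropyl]phenyl}-3-methylbutan-1-one, both epimers at C1 of the chain | CC(C)CC(=O)c1c(OCc2ccccc2)cc(OCc2ccccc2)c(C(O)[C@@H](O)CO)c1O | intermediate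
14 | 3,5-bis(benzyloxy)-6-({(4R)-2-[4,6-bis(benzyloxy)-7-(3-methylbutanoyl)-1-benzofuran-2-yl]-1,3,2-dioxaborolan-4-yl}methylidene)-2-(3-methylbutanoyl)cyclohexa-2,4-dien-1-one (boron-bound o-quinone methide, not isolated) | O=C1C(C(=O)CC(C)C)=C(OCc2ccccc2)C=C(OCc2ccccc2)C1=C[C@@H]1COB(c2cc3c(OCc4ccccc4)cc(OCc4ccccc4)c(C(=O)CC(C)C)c3o2)O1 | intermediate
15 | 1-[4,6-bis(benzyloxy)-3-{(1S,2R)-1-[4,6-bis(benzyloxy)-7-(3-methylbutanoyl)-1-benzofuran-2-yl]-2,3-dihydroxypropyl}-2-hydroxyphenyl]-3-methylbutan-1-one | CC(C)CC(=O)c1c(OCc2ccccc2)cc(OCc2ccccc2)c([C@H](c2cc3c(OCc4ccccc4)cc(OCc4ccccc4)c(C(=O)CC(C)C)c3o2)[C@@H](O)CO)c1O | intermediate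
16 | 1-[3-{(1S,2R)-1-[4,6-dihydroxy-7-(3-methylbutanoyl)-1-benzofuran-2-yl]-2,3-dihydroxypropyl}-2,4,6-trihydroxyphenyl]-3-methylbutan-1-one | CC(C)CC(=O)c1c(O)cc(O)c([C@H](c2cc3c(O)cc(O)c(C(=O)CC(C)C)c3o2)[C@@H](O)CO)c1O | target

**Step count and risks**

Total steps: 10. Longest linear sequence: 8 (steps 1, 2, 3, 4, 5, 6, 9, 10).

Steps most likely to fail:

1. Step 9 (proposed new method). The boron-to-carbon transfer may occur without guidance from the neighbouring oxygen, giving poor facial selectivity. The quinone methide may also be lost by tautomerisation (1,2-hydrogen shift towards an α-hydroxy ketone), or protodeboronation may outrun the transfer. The fallback uses known chemistry with catalyst control in place of hydroxyl direction; it sets out from 12 and 10. 12 is converted with ethanol and a trace of acid into the benzylic ethyl ether F1, and 10 is esterified with propan-2-ol to the diisopropyl boronate F2. The two are joined by the chiral-biphenol-catalysed 1,4-addition of aryl boronates to o-quinone methides (3,3'-dibromo-BINOL, the enantiomer that directs the heteroaryl group to the required face, toluene, 4 Å MS), which should give the coupled acetonide F3. Aqueous acetic acid then removes the acetonide, and the route is rejoined at 15.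

2. Step 7. The ketone-chelated magnesium phenolate may be too weak a carbon nucleophile, the base may add to the ketone, or the adduct may lose water and oligomerise. The fallback sets out from 4 and 11 and uses a boronic-acid-templated ortho-hydroxyalkylation (phenylboronic acid, cat. propionic acid, toluene, azeotropic removal of water). This should give the cyclic phenylboronate F4, in which the adduct is protected as it forms. Oxidative removal of boron (H2O2, THF) returns the route at 12.

3. Step 8. Ionisation at the benzylic carbinol during the acid treatment may be followed by an irreversible 1,2-hydride shift or by Friedel–Crafts self-condensation (epimerisation alone is harmless). The fallback sets out from 12 and makes the ionisation productive: acid-catalysed methanolysis (PPTS, MeOH, rt) removes the acetonide while the solvent captures the quinone methide, which should give the benzylic methyl ether diol F5. F5 takes the place of 13 in step 9, methanol leaving instead of water, and the route is rejoined at 15.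

Further compounds

F1 | step 9 | 1-[4,6-bis(benzyloxy)-3-{[(4S)-2,2-dimethyl-1,3-dioxolan-4-yl](ethoxy)methyl}-2-hydroxyphenyl]-3-methylbutan-1-one, both benzylic epimers | CC(C)CC(=O)c1c(OCc2ccccc2)cc(OCc2ccccc2)c(C(OCC)[C@@H]2COC(C)(C)O2)c1O
F2 | step 9 | dipropan-2-yl [4,6-bis(benzyloxy)-7-(3-methylbutanoyl)-1-benzofuran-2-yl]boronate | CC(C)CC(=O)c1c(OCc2ccccc2)cc(OCc2ccccc2)c2cc(B(OC(C)C)OC(C)C)oc12
F3 | step 9 | 1-[4,6-bis(benzyloxy)-3-{(S)-[4,6-bis(benzyloxy)-7-(3-methylbutanoyl)-1-benzofuran-2-yl][(4R)-2,2-dimethyl-1,3-dioxolan-4-yl]methyl}-2-hydroxyphenyl]-3-methylbutan-1-one | CC(C)CC(=O)c1c(OCc2ccccc2)cc(OCc2ccccc2)c([C@H](c2cc3c(OCc4ccccc4)cc(OCc4ccccc4)c(C(=O)CC(C)C)c3o2)[C@@H]2COC(C)(C)O2)c1O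
F4 | step 7 | 1-{5,7-bis(benzyloxy)-4-[(4S)-2,2-dimethyl-1,3-dioxolan-4-yl]-2-phenyl-4H-1,3,2-benzodioxaborinin-8-yl}-3-methylbutan-1-one, both epimers at C4 | CC(C)CC(=O)c1c(OCc2ccccc2)cc(OCc2ccccc2)c2C([C@@H]3COC(C)(C)O3)OB(c3ccccc3)Oc12
F5 | step 8 | 1-{4,6-bis(benzyloxy)-3-[(2S)-2,3-dihydroxy-1-methoxypropyl]-2-hydroxyphenyl}-3-methylbutan-1-one, both epimers at C1 of the chain | CC(C)CC(=O)c1c(OCc2ccccc2)cc(OCc2ccccc2)c(C(OC)[C@@H](O)CO)c1O
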